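The flasks hold 0.80 M of first end groups and from 0.300 M to 2.50 M of second end groups.

all flasks: first end groups 0.80 M

| flask | second end groups | temperature | remark | time |
|---|---|---|---|---|
| Sunday's | 0.32 M | 85 °C | run made earlier |  |
| Wednesday's | 0.93 M | 96 °C | run made earlier |  |
| Monday's | 2.1 M | 85 °C | run made earlier |  |
| autumn | 1.20 M | 90 °C |  | 2.5 d |
| dawn | 0.300 M | 90 °C |  | 2.5 d |
| winter | 0.840 M | 90 °C |  | 2.5 d |
| noon | 2.50 M | 90 °C |  | 2.5 d |
| summer | 1.50 M | 90 °C |  | 2.5 d |
| midnight | 0.600 M | 90 °C |  | 2.5 d |

- Sunday's (time / h: links / %): 2.50: 2.9; 8.00: 4.8; 15.0: 6.4; 20.0: 7.0; 30.0: 6.7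
- Wednesday's (time / h: links / %): 2.50: 9.7; 8.00: 17.0; 15.0: 17.7; 20.0: 17.5; 30.0: 16.1
- Monday's (time / h: links / %): 6.00: 21.4; 12.0: 31.7; 20.0: 36.9; 25.0: 38.0; 30.0: 39.4

(readings scatter by 0.5 percentage points)



- the flasks put in order of amount of links, in percent of the first end groups charged, best first, at 2.5 d (autumn / dawn / winter / noon / summer / midnight)
- the same order at 10 d (autumn / dawn / winter / noon / summer / midnight)
- the amount of links, in percent of the first end groups charged of the flask you put first, at 2.5 d
- the amount of links, in percent of the first end groups charged of the flask you put last, at 2.5 d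

Take the main step first: first end groups + second end groups → links. It gives one link per second end group, so Sunday's charge allows 40.0% of the first end groups charged. Yet Sunday's readings stop near 7.0%, and Wednesday's turn down after 17.7%.

Now add a second step, assumed here: first end groups also consume links. Both rates then carry c(first end groups), which cancels in their ratio, and time goes with it:

dc(links)/dc(second end groups) = −1 + s · c(links)/c(second end groups)

Here s, the selectivity factor, is the rate constant of the second step over that of the first. Links rise while c(links) stays below c(second end groups)/s. Integrated, the equation makes the peak a fixed share of the charged second end groups, set by s. Call it the peak share f, peak c(links) over charged c(second end groups).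

The readings give:

Sunday, 85 °C: f = 0.175

Wednesday, 96 °C: f = 0.152

These temperatures lie either side of 90 °C, so the mean serves:

f = 0.164

Multiplied by the charge of second end groups, f gives each flask a ceiling, and the ceiling rises with that charge. The order by ceiling is therefore the order by second end groups.

Last, add the supply of first end groups. Both steps consume them, and both stop when c(first end groups) reaches zero. Monday's ceiling is 45.9%, and its readings show no downturn: the last two go from 38.0% to 39.4%. Monday's last reading at 30.0 h stands at 0.858 of that ceiling, and the same fraction is taken over for noon as a rough estimate: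

noon: ceiling 51.1%, expected 43.9%

Dawn has a ceiling of 6.14%. It holds less second than first end groups, and 2.5 d is longer than Sunday's 20.0 h to the peak, so dawn is expected past its peak and below that ceiling.

The forecast gave noon > summer > autumn > winter > midnight > dawn at 2.5 d and noon > summer > autumn > winter > midnight > dawn at 10 d, with 37% (30% to 43%) for noon, under the ceiling reckoning's 43.9%, and 5.8% (4.5% to 7.2%) for dawn, holding that “every flask has reached its plateau”.

The flasks give noon > summer > autumn > winter > midnight > dawn at 2.5 d and noon > summer > autumn > winter > midnight > dawn at 10 d, with noon at 44.3% and dawn at 3.34%.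

    second end groups → decomposed reagent (k = 3.10 × 10⁻⁷ s⁻¹, Ea = 126 kJ mol⁻¹)
    first end groups + second end groups → links (k = 1.10 × 10⁻⁵ M⁻¹ s⁻¹, Ea = 78.0 kJ mol⁻¹)
    first end groups + links → side product (k = 4.20 × 10⁻⁵ M⁻¹ s⁻¹, Ea = 97.0 kJ mol⁻¹)
    (constants at 90 °C)

Noon stands under its ceiling of 51.1%, with 0.055% of its first end groups left. In dawn, links were made 1.02 times as fast as used up at 0.655 d, and 0.742 times as fast at 2.50 d, with 50% of the first end groups still present. Dawn's 3.34% lies below its ceiling of 6.14%. A neighbour of dawn charged with 0.32 M of first end groups has the same second end groups, so f gives it a ceiling of 15.4%, and it holds 14.7%.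

(The runs come from a simulation with made-up constants.)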